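## Retrosynthetic overview

1. The target is a (3S,4R,5S)-oxolane (O1, C2 to C5) whose ring-B phenol is etherified by an erythro guaiacylglycerol unit (C7''–C9''). The plan rests on C2 of the oxolane: it is benzylic, bound to O1 and para to the free phenolic OH of ring C. The O1–C2 bond is therefore made last, by dehydrogenating a ring-C 4-alkylphenol to its para-quinone methide and letting the C5 hydroxyl add (27 ⇐ 25).
2. Acyclic triol 25 ⇐ LiAlH4 reduction of a doubly benzylated (S)-malic acid. C3 is alkylated with ring-C bromide 4 (dianion, anti). C2 is alkylated with ring-B bromide 21 through the cis pivalaldehyde dioxolanone (retention).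
3. Bromide 21 ⇐ auxiliary-controlled syn-aldol of a ring-B aryloxyacetyl imide with O-benzylvanillin (C7''–C8'' bond), Mitsunobu inversion at C7'' to erythro, then acetonide.
4. Ring order: the 1,3-dioxane acetonide is only a protecting ring. The oxolane is the single skeletal ring and is closed in the key step, followed by acetonide hydrolysis and hydrogenolysis.
5. Phenol protection is orthogonal: ring C allyl (removed just before the oxidation), ring A benzyl (removed last).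

Key step: step 18

Remark: locants are oxolane O1, C2 (ring C), C3 (CH2OH), C4 (OH and ring-B benzyl), C5, and side chain C7'' (ring-A carbinol), C8'' (aryl ether), C9''. Imide 11 is assumed to be a catalogue compound; otherwise it is one acylation from (4R)-4-benzyloxazolidin-2-one and chloroacetyl chloride.

## Route

Step 1
Reactants: 1 vanillin
Product: 2 4-(allyloxy)-3-methoxybenzaldehyde
Conditions: allyl bromide, K2CO3, DMF, rt
Reagents that add atoms: allyl bromide, C=CCBr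
Why: Williamson ether synthesis on the phenoxide; the allyl ether should survive every base, acid and hydride step up to its release in step 17.

Step 2
Reactants: 2 4-(allyloxy)-3-methoxybenzaldehyde
Product: 3 [4-(allyloxy)-3-methoxyphenyl]methanol
Conditions: NaBH4, MeOH, 0 °C
Reagents that add atoms: none
Why: Borohydride reduction of an aromatic aldehyde; the allyl ether is inert.

Step 3
Reactants: 3 [4-(allyloxy)-3-methoxyphenyl]methanol
Product: 4 4-(allyloxy)-3-methoxybenzyl bromide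
Conditions: PBr3, Et2O, 0 °C
Reagents that add atoms: phosphorus tribromide, BrP(Br)Br
Why: Standard bromination of an electron-rich benzyl alcohol through its phosphite ester; the bromide is used directly.

Step 4
Reactants: 5 dimethyl (S)-malate; 4 4-(allyloxy)-3-methoxybenzyl bromide
Product: 7 dimethyl (2S,3R)-3-[4-(allyloxy)-3-methoxybenzyl]-2-hydroxybutanedioate, via dilithium alkoxide-enolate of dimethyl malate 6 (not isolated)
Conditions: LiN(SiMe3)2 (2.1 equiv), THF, −78 → −20 °C; then 4, −78 → 0 °C; AcOH quench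
Reagents that add atoms: none
Why: Fráter–Seebach alkylation: the chelated alkoxide-enolate dianion is alkylated anti to the alkoxide oxygen, which sets C3 as R; the minor syn isomer is to be removed by chromatography.

Step 5
Reactants: 7 dimethyl (2S,3R)-3-[4-(allyloxy)-3-methoxybenzyl]-2-hydroxybutanedioate
Product: 8 (2S,3R)-3-[4-(allyloxy)-3-methoxybenzyl]-2-hydroxybutanedioic acid
Conditions: KOH, MeOH–H2O, rt; then HCl to pH 1
Reagents that add atoms: potassium hydroxide, [K+].[OH-]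
Why: Saponification of both methyl esters; C3 should not epimerise because it sits alpha to a carboxylate.

Step 6
Reactants: 8 (2S,3R)-3-[4-(allyloxy)-3-methoxybenzyl]-2-hydroxybutanedioic acid
Product: 9 (2R)-3-[4-(allyloxy)-3-methoxyphenyl]-2-[(2S,4S)-2-tert-butyl-5-oxo-1,3-dioxolan-4-yl]propanoic acid
Conditions: t-BuCHO, TsOH·H2O (cat.), H2SO4 (cat.), pentane, reflux, water separator
Reagents that add atoms: pivalaldehyde, CC(C)(C)C=O
Why: Acetalisation of the alpha-hydroxy acid to the five-membered dioxolanone (self-regeneration of stereocentres); the new acetal carbon is set S by the preference for the cis-2,5-disubstituted ring, and the cis isomer is to be purified by crystallisation.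

Step 7
Reactants: 10 methyl vanillate; 11 (4R)-4-benzyl-3-(chloroacetyl)-1,3-oxazolidin-2-one
Product: 12 methyl 4-{2-[(4R)-4-benzyl-2-oxo-1,3-oxazolidin-3-yl]-2-oxoethoxy}-3-methoxybenzoate
Conditions: K2CO3, NaI (cat.), acetone, 50 °C
Reagents that add atoms: none
Why: Williamson displacement of the activated alpha-chloro imide by the weakly basic phenoxide, faster than acyl transfer from the imide.

Step 8
Reactants: 12 methyl 4-{2-[(4R)-4-benzyl-2-oxo-1,3-oxazolidin-3-yl]-2-oxoethoxy}-3-methoxybenzoate; 13 4-(benzyloxy)-3-methoxybenzaldehyde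
Product: 15 methyl 4-({(2R,3S)-1-[(4R)-4-benzyl-2-oxo-1,3-oxazolidin-3-yl]-3-[4-(benzyloxy)-3-methoxyphenyl]-3-hydroxy-1-oxopropan-2-yl}oxy)-3-methoxybenzoate, via Z-dibutylboron enolate 14 (not isolated)
Conditions: Bu2BOTf, i-Pr2NEt, CH2Cl2, −78 → 0 °C; then 13, −78 → 0 °C; pH 7 buffer, MeOH, H2O2
Reagents that add atoms: none
Why: Evans syn-aldol: the Z-boron enolate reacts through a Zimmerman–Traxler chair on the face away from the auxiliary benzyl group, giving the 2R,3S syn (threo) adduct and so fixing C8''.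

Step 9
Reactants: 15 methyl 4-({(2R,3S)-1-[(4R)-4-benzyl-2-oxo-1,3-oxazolidin-3-yl]-3-[4-(benzyloxy)-3-methoxyphenyl]-3-hydroxy-1-oxopropan-2-yl}oxy)-3-methoxybenzoate
Product: 16 methyl 4-({(1S,2S)-1-[4-(benzyloxy)-3-methoxyphenyl]-1,3-dihydroxypropan-2-yl}oxy)-3-methoxybenzoate
Conditions: NaBH4, THF–H2O, 0 °C → rt
Reagents that add atoms: none
Why: Reductive cleavage of the N-acyloxazolidinone to the primary alcohol with release of the auxiliary; NaBH4 should not touch the electron-rich aryl methyl ester.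

Step 10
Reactants: 16 methyl 4-({(1S,2S)-1-[4-(benzyloxy)-3-methoxyphenyl]-1,3-dihydroxypropan-2-yl}oxy)-3-methoxybenzoate
Product: 17 (1R,2S)-1-[4-(benzyloxy)-3-methoxyphenyl]-2-[2-methoxy-4-(methoxycarbonyl)phenoxy]propane-1,3-diyl bis(4-nitrobenzoate)
Conditions: 4-O2NC6H4CO2H (3 equiv), PPh3 (3 equiv), DIAD (3 equiv), THF, −20 °C → rt
Reagents that add atoms: 4-nitrobenzoic acid, O=C(O)c1ccc(cc1)[N+](=O)[O-]
Why: Mitsunobu esterification: the primary hydroxyl is acylated and the benzylic alkoxyphosphonium at C7'' is displaced by carboxylate with inversion (S to R), turning threo into erythro.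

Step 11
Reactants: 17 (1R,2S)-1-[4-(benzyloxy)-3-methoxyphenyl]-2-[2-methoxy-4-(methoxycarbonyl)phenoxy]propane-1,3-diyl bis(4-nitrobenzoate)
Product: 18 methyl 4-({(1R,2S)-1-[4-(benzyloxy)-3-methoxyphenyl]-1,3-dihydroxypropan-2-yl}oxy)-3-methoxybenzoate
Conditions: K2CO3 (cat.), MeOH, rt
Reagents that add atoms: none
Why: Zemplén-type transesterification removes both activated nitrobenzoates by acyl–oxygen cleavage, so C7'' is untouched, and exchange at the aryl methyl ester is degenerate in methanol.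

Step 12
Reactants: 18 methyl 4-({(1R,2S)-1-[4-(benzyloxy)-3-methoxyphenyl]-1,3-dihydroxypropan-2-yl}oxy)-3-methoxybenzoate
Product: 19 methyl 4-({(4R,5S)-4-[4-(benzyloxy)-3-methoxyphenyl]-2,2-dimethyl-1,3-dioxan-5-yl}oxy)-3-methoxybenzoate
Conditions: Me2C(OMe)2, PPTS (cat.), acetone, rt
Reagents that add atoms: 2,2-dimethoxypropane, COC(C)(C)OC
Why: Transacetalisation of the 1,3-diol; the erythro diol gives the trans-4,5-diequatorial 1,3-dioxane.

Step 13
Reactants: 19 methyl 4-({(4R,5S)-4-[4-(benzyloxy)-3-methoxyphenyl]-2,2-dimethyl-1,3-dioxan-5-yl}oxy)-3-methoxybenzoate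
Product: 20 [4-({(4R,5S)-4-[4-(benzyloxy)-3-methoxyphenyl]-2,2-dimethyl-1,3-dioxan-5-yl}oxy)-3-methoxyphenyl]methanol
Conditions: LiAlH4, THF, 0 °C
Reagents that add atoms: none
Why: Hydride reduction of the benzoate ester; acetonide, benzyl ether and aryl ethers are inert to LiAlH4.

Step 14
Reactants: 20 [4-({(4R,5S)-4-[4-(benzyloxy)-3-methoxyphenyl]-2,2-dimethyl-1,3-dioxan-5-yl}oxy)-3-methoxyphenyl]methanol
Product: 21 (4R,5S)-4-[4-(benzyloxy)-3-methoxyphenyl]-5-[4-(bromomethyl)-2-methoxyphenoxy]-2,2-dimethyl-1,3-dioxane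
Conditions: CBr4, PPh3, CH2Cl2, 0 °C
Reagents that add atoms: carbon tetrabromide, BrC(Br)(Br)Br
Why: Appel bromination under neutral conditions spares the acetonide; the reactive benzylic bromide is used at once.

Step 15
Reactants: 9 (2R)-3-[4-(allyloxy)-3-methoxyphenyl]-2-[(2S,4S)-2-tert-butyl-5-oxo-1,3-dioxolan-4-yl]propanoic acid; 21 (4R,5S)-4-[4-(benzyloxy)-3-methoxyphenyl]-5-[4-(bromomethyl)-2-methoxyphenoxy]-2,2-dimethyl-1,3-dioxane
Product: 23 (2R)-3-[4-(allyloxy)-3-methoxyphenyl]-2-[(2S,4S)-4-[4-({(4R,5S)-4-[4-(benzyloxy)-3-methoxyphenyl]-2,2-dimethyl-1,3-dioxan-5-yl}oxy)-3-methoxybenzyl]-2-tert-butyl-5-oxo-1,3-dioxolan-4-yl]propanoic acid, via dilithium carboxylate-enolate 22 (not isolated)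
Conditions: LiN(SiMe3)2 (2.1 equiv), THF, −78 °C; then 21, −78 → −30 °C; AcOH quench; crude acid taken on
Reagents that add atoms: none
Why: Enolate alkylation of the dioxolanone (self-regeneration of stereocentres): the benzyl bromide enters anti to the tert-butyl group and takes the place of the former hydrogen, so the quaternary carbinol carbon (future C4) forms with overall retention as S, while the carboxylate keeps the neighbouring C–H from enolising.

Step 16
Reactants: 23 (2R)-3-[4-(allyloxy)-3-methoxyphenyl]-2-[(2S,4S)-4-[4-({(4R,5S)-4-[4-(benzyloxy)-3-methoxyphenyl]-2,2-dimethyl-1,3-dioxan-5-yl}oxy)-3-methoxybenzyl]-2-tert-butyl-5-oxo-1,3-dioxolan-4-yl]propanoic acid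
Product: 24 (2S,3S)-3-[4-(allyloxy)-3-methoxybenzyl]-2-[4-({(4R,5S)-4-[4-(benzyloxy)-3-methoxyphenyl]-2,2-dimethyl-1,3-dioxan-5-yl}oxy)-3-methoxybenzyl]butane-1,2,4-triol
Conditions: LiAlH4, THF, 0 °C → reflux
Reagents that add atoms: none
Why: LiAlH4 reduces the carboxylic acid and the dioxolanone carbonyl to the two CH2OH groups and the acylal collapses to free the tertiary hydroxyl; no stereocentre is touched.

Step 17
Reactants: 24 (2S,3S)-3-[4-(allyloxy)-3-methoxybenzyl]-2-[4-({(4R,5S)-4-[4-(benzyloxy)-3-methoxyphenyl]-2,2-dimethyl-1,3-dioxan-5-yl}oxy)-3-methoxybenzyl]butane-1,2,4-triol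
Product: 25 (2S,3S)-2-[4-({(4R,5S)-4-[4-(benzyloxy)-3-methoxyphenyl]-2,2-dimethyl-1,3-dioxan-5-yl}oxy)-3-methoxybenzyl]-3-(4-hydroxy-3-methoxybenzyl)butane-1,2,4-triol
Conditions: Pd(PPh3)4 (5 mol %), morpholine, THF, rt
Reagents that add atoms: none
Why: Tsuji–Trost deallylation: zerovalent palladium ionises the aryl allyl ether and morpholine traps the allyl fragment, leaving the benzyl ether, acetonide and alcohols untouched.

Step 18
Reactants: 25 (2S,3S)-2-[4-({(4R,5S)-4-[4-(benzyloxy)-3-methoxyphenyl]-2,2-dimethyl-1,3-dioxan-5-yl}oxy)-3-methoxybenzyl]-3-(4-hydroxy-3-methoxybenzyl)butane-1,2,4-triol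
Product: 27 (3S,4R,5S)-3-[4-({(4R,5S)-4-[4-(benzyloxy)-3-methoxyphenyl]-2,2-dimethyl-1,3-dioxan-5-yl}oxy)-3-methoxybenzyl]-5-(4-hydroxy-3-methoxyphenyl)-4-(hydroxymethyl)oxolan-3-ol, via para-quinone methide 26 (not isolated)
Conditions: DDQ (1.05 equiv), anhydrous 1,4-dioxane, rt, dark
Reagents that add atoms: none
Why: DDQ forms a charge-transfer complex with the electron-rich ring-C guaiacol and removes the phenolic hydrogen and the benzylic hydride from C2, giving para-quinone methide 26 and the hydroquinone, which is poorly soluble in dioxane and so should leave little acid in solution. The closest known reaction type is the quinone dehydrogenation of 4-alkylphenols with internal hydroxyl capture, as used to turn phenolic dibenzylbutanediols into 7,9'-epoxylignans. The oxolane closes by 5-exo-trig oxa-1,6-addition of the C5 hydroxyl (the CH2OH on carbinol carbon C4) to the methide carbon, which forms O1–C2 and restores the phenol. The new stereocentre C2 is controlled by the adjacent C3 centre: the aryl group should end up trans to the C3 hydroxymethyl (2S in the locants used here), and because the addition is reversible through the quinone methide this is also the thermodynamic isomer. The step needs selectivity among three rings and three hydroxyls, which the substrate secures because only ring C has a free para-hydroxyl (ring B is an aryl ether; ring A is a benzyl ether whose benzylic acetal C–H is oxidised far more slowly) and the C4 and C3-arm hydroxyls could only give oxetanes. One equivalent of oxidant and the absence of acid guard against a second oxidation at C2 and against Friedel–Crafts capture by ring B.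

Step 19
Reactants: 27 (3S,4R,5S)-3-[4-({(4R,5S)-4-[4-(benzyloxy)-3-methoxyphenyl]-2,2-dimethyl-1,3-dioxan-5-yl}oxy)-3-methoxybenzyl]-5-(4-hydroxy-3-methoxyphenyl)-4-(hydroxymethyl)oxolan-3-ol
Product: 28 (3S,4R,5S)-3-[4-({(1R,2S)-1-[4-(benzyloxy)-3-methoxyphenyl]-1,3-dihydroxypropan-2-yl}oxy)-3-methoxybenzyl]-5-(4-hydroxy-3-methoxyphenyl)-4-(hydroxymethyl)oxolan-3-ol
Conditions: AcOH–H2O–THF (3:1:1), rt
Reagents that add atoms: none
Why: Mild acetal hydrolysis of the 1,3-dioxane acetonide; the acid is kept weak and cold because the C2 benzylic ether of the oxolane is para to a free phenol.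

Step 20
Reactants: 28 (3S,4R,5S)-3-[4-({(1R,2S)-1-[4-(benzyloxy)-3-methoxyphenyl]-1,3-dihydroxypropan-2-yl}oxy)-3-methoxybenzyl]-5-(4-hydroxy-3-methoxyphenyl)-4-(hydroxymethyl)oxolan-3-ol
Product: 29 (3S,4R,5S)-3-[4-({(1R,2S)-1,3-dihydroxy-1-(4-hydroxy-3-methoxyphenyl)propan-2-yl}oxy)-3-methoxybenzyl]-5-(4-hydroxy-3-methoxyphenyl)-4-(hydroxymethyl)oxolan-3-ol
Conditions: H2 (1 atm), Pd/C (palladium on carbon), EtOAc–MeOH, rt, stopped at one equivalent of uptake
Reagents that add atoms: none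
Why: Hydrogenolysis of the aryl benzyl ether, which is much faster than cleavage of the secondary benzylic C–O bonds at C2 and C7''.

## Compound list

1 | vanillin | COc1cc(C=O)ccc1O | starting material
2 | 4-(allyloxy)-3-methoxybenzaldehyde | C=CCOc1ccc(C=O)cc1OC | intermediate
3 | [4-(allyloxy)-3-methoxyphenyl]methanol | C=CCOc1ccc(CO)cc1OC | intermediate
4 | 4-(allyloxy)-3-methoxybenzyl bromide | C=CCOc1ccc(CBr)cc1OC | intermediate
5 | dimethyl (S)-malate | COC(=O)C[C@H](O)C(=O)OC | starting material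
6 | dilithium alkoxide-enolate of dimethyl malate (enolate geometry not specified) | [Li+].[Li+].COC(=O)[C@@H]([O-])C=C([O-])OC | intermediate
7 | dimethyl (2S,3R)-3-[4-(allyloxy)-3-methoxybenzyl]-2-hydroxybutanedioate | COC(=O)[C@H](Cc1ccc(OCC=C)c(OC)c1)[C@H](O)C(=O)OC | intermediate
8 | (2S,3R)-3-[4-(allyloxy)-3-methoxybenzyl]-2-hydroxybutanedioic acid | OC(=O)[C@H](Cc1ccc(OCC=C)c(OC)c1)[C@H](O)C(=O)O | intermediate
9 | (2R)-3-[4-(allyloxy)-3-methoxyphenyl]-2-[(2S,4S)-2-tert-butyl-5-oxo-1,3-dioxolan-4-yl]propanoic acid | OC(=O)[C@H](Cc1ccc(OCC=C)c(OC)c1)[C@@H]2O[C@H](C(C)(C)C)OC2=O | intermediate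
10 | methyl vanillate (methyl 4-hydroxy-3-methoxybenzoate) | COC(=O)c1ccc(O)c(OC)c1 | starting material
11 | (4R)-4-benzyl-3-(chloroacetyl)-1,3-oxazolidin-2-one | O=C(CCl)N1[C@H](Cc2ccccc2)COC1=O | starting material
12 | methyl 4-{2-[(4R)-4-benzyl-2-oxo-1,3-oxazolidin-3-yl]-2-oxoethoxy}-3-methoxybenzoate | COC(=O)c1ccc(OCC(=O)N2[C@H](Cc3ccccc3)COC2=O)c(OC)c1 | intermediate
13 | 4-(benzyloxy)-3-methoxybenzaldehyde | COc1cc(C=O)ccc1OCc2ccccc2 | starting material
14 | Z-dibutylboron enolate of 12 | COC(=O)c1ccc(O/C=C(\OB(CCCC)CCCC)N2[C@H](Cc3ccccc3)COC2=O)c(OC)c1 | intermediate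
15 | methyl 4-({(2R,3S)-1-[(4R)-4-benzyl-2-oxo-1,3-oxazolidin-3-yl]-3-[4-(benzyloxy)-3-methoxyphenyl]-3-hydroxy-1-oxopropan-2-yl}oxy)-3-methoxybenzoate | COC(=O)c1ccc(O[C@H]([C@@H](O)c2ccc(OCc3ccccc3)c(OC)c2)C(=O)N4[C@H](Cc5ccccc5)COC4=O)c(OC)c1 | intermediate
16 | methyl 4-({(1S,2S)-1-[4-(benzyloxy)-3-methoxyphenyl]-1,3-dihydroxypropan-2-yl}oxy)-3-methoxybenzoate (threo) | COc1cc([C@H](O)[C@H](CO)Oc2ccc(C(=O)OC)cc2OC)ccc1OCc3ccccc3 | intermediate
17 | (1R,2S)-1-[4-(benzyloxy)-3-methoxyphenyl]-2-[2-methoxy-4-(methoxycarbonyl)phenoxy]propane-1,3-diyl bis(4-nitrobenzoate) | COc1cc([C@@H](OC(=O)c4ccc(cc4)[N+](=O)[O-])[C@H](COC(=O)c5ccc(cc5)[N+](=O)[O-])Oc2ccc(C(=O)OC)cc2OC)ccc1OCc3ccccc3 | intermediate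
18 | methyl 4-({(1R,2S)-1-[4-(benzyloxy)-3-methoxyphenyl]-1,3-dihydroxypropan-2-yl}oxy)-3-methoxybenzoate (erythro) | COc1cc([C@@H](O)[C@H](CO)Oc2ccc(C(=O)OC)cc2OC)ccc1OCc3ccccc3 | intermediate
19 | methyl 4-({(4R,5S)-4-[4-(benzyloxy)-3-methoxyphenyl]-2,2-dimethyl-1,3-dioxan-5-yl}oxy)-3-methoxybenzoate | COc1cc([C@H]2OC(C)(C)OC[C@@H]2Oc3ccc(C(=O)OC)cc3OC)ccc1OCc4ccccc4 | intermediate
20 | [4-({(4R,5S)-4-[4-(benzyloxy)-3-methoxyphenyl]-2,2-dimethyl-1,3-dioxan-5-yl}oxy)-3-methoxyphenyl]methanol | COc1cc([C@H]2OC(C)(C)OC[C@@H]2Oc3ccc(CO)cc3OC)ccc1OCc4ccccc4 | intermediate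
21 | (4R,5S)-4-[4-(benzyloxy)-3-methoxyphenyl]-5-[4-(bromomethyl)-2-methoxyphenoxy]-2,2-dimethyl-1,3-dioxane | COc1cc([C@H]2OC(C)(C)OC[C@@H]2Oc3ccc(CBr)cc3OC)ccc1OCc4ccccc4 | intermediate
22 | dilithium carboxylate-enolate of 9 | [Li+].[Li+].[O-]C(=O)[C@H](Cc1ccc(OCC=C)c(OC)c1)C2=C([O-])O[C@@H](C(C)(C)C)O2 | intermediate
23 | (2R)-3-[4-(allyloxy)-3-methoxyphenyl]-2-[(2S,4S)-4-[4-({(4R,5S)-4-[4-(benzyloxy)-3-methoxyphenyl]-2,2-dimethyl-1,3-dioxan-5-yl}oxy)-3-methoxybenzyl]-2-tert-butyl-5-oxo-1,3-dioxolan-4-yl]propanoic acid | COc1cc([C@H]2OC(C)(C)OC[C@@H]2Oc3ccc(C[C@]4(O[C@H](C(C)(C)C)OC4=O)[C@@H](Cc5ccc(OCC=C)c(OC)c5)C(=O)O)cc3OC)ccc1OCc6ccccc6 | intermediate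
24 | (2S,3S)-3-[4-(allyloxy)-3-methoxybenzyl]-2-[4-({(4R,5S)-4-[4-(benzyloxy)-3-methoxyphenyl]-2,2-dimethyl-1,3-dioxan-5-yl}oxy)-3-methoxybenzyl]butane-1,2,4-triol | COc1cc([C@H]2OC(C)(C)OC[C@@H]2Oc3ccc(C[C@@]([C@H](CO)Cc4ccc(OCC=C)c(OC)c4)(O)CO)cc3OC)ccc1OCc5ccccc5 | intermediate
25 | (2S,3S)-2-[4-({(4R,5S)-4-[4-(benzyloxy)-3-methoxyphenyl]-2,2-dimethyl-1,3-dioxan-5-yl}oxy)-3-methoxybenzyl]-3-(4-hydroxy-3-methoxybenzyl)butane-1,2,4-triol | COc1cc([C@H]2OC(C)(C)OC[C@@H]2Oc3ccc(C[C@@]([C@H](CO)Cc4ccc(O)c(OC)c4)(O)CO)cc3OC)ccc1OCc5ccccc5 | intermediate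
26 | para-quinone methide of 25 (exocyclic alkene geometry not specified) | COc1cc([C@H]2OC(C)(C)OC[C@@H]2Oc3ccc(C[C@@]([C@H](CO)C=C4C=CC(=O)C(OC)=C4)(O)CO)cc3OC)ccc1OCc5ccccc5 | intermediate
27 | (3S,4R,5S)-3-[4-({(4R,5S)-4-[4-(benzyloxy)-3-methoxyphenyl]-2,2-dimethyl-1,3-dioxan-5-yl}oxy)-3-methoxybenzyl]-5-(4-hydroxy-3-methoxyphenyl)-4-(hydroxymethyl)oxolan-3-ol | COc1cc([C@H]2OC(C)(C)OC[C@@H]2Oc3ccc(C[C@@]4(O)CO[C@H](c5ccc(O)c(OC)c5)[C@H]4CO)cc3OC)ccc1OCc6ccccc6 | intermediate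
28 | (3S,4R,5S)-3-[4-({(1R,2S)-1-[4-(benzyloxy)-3-methoxyphenyl]-1,3-dihydroxypropan-2-yl}oxy)-3-methoxybenzyl]-5-(4-hydroxy-3-methoxyphenyl)-4-(hydroxymethyl)oxolan-3-ol | COc1cc([C@@H](O)[C@H](CO)Oc2ccc(C[C@@]3(O)CO[C@H](c4ccc(O)c(OC)c4)[C@H]3CO)cc2OC)ccc1OCc5ccccc5 | intermediate
29 | (3S,4R,5S)-3-[4-({(1R,2S)-1,3-dihydroxy-1-(4-hydroxy-3-methoxyphenyl)propan-2-yl}oxy)-3-methoxybenzyl]-5-(4-hydroxy-3-methoxyphenyl)-4-(hydroxymethyl)oxolan-3-ol (CNP0350466.2) | COc1cc([C@@H](O)[C@H](CO)Oc2ccc(C[C@@]3(O)CO[C@H](c4ccc(O)c(OC)c4)[C@H]3CO)cc2OC)ccc1O | target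

## Step count and risk

Total step count: 20. Longest linear sequence: 14 steps (steps 7 to 14, then 15 to 20).

Steps most likely to fail:

Step 18 (key oxidation). Possible failures are a second hydride abstraction at C2 of the product, competing oxidation at the ring-A benzylic acetal C–H, tautomerisation of the quinone methide to a styrene, or C-alkylation by ring B. The fallback separates oxidation from ring closure. Setting out from 25, the oxidation is run with DDQ in CH2Cl2–MeOH at −20 °C so that solvent methanol intercepts quinone methide 26. The benzylic methyl ether (2S,3R)-2-[4-({(4R,5S)-4-[4-(benzyloxy)-3-methoxyphenyl]-2,2-dimethyl-1,3-dioxan-5-yl}oxy)-3-methoxybenzyl]-3-[(4-hydroxy-3-methoxyphenyl)(methoxy)methyl]butane-1,2,4-triol F1 is isolated as its epimer mixture, together with any 27 already formed. F1 is then warmed with catalytic PPTS in MeCN, where the para-hydroxybenzyl ether ionises reversibly and exchanges methanol for the C5 hydroxyl under thermodynamic control, coming back to the route at 27.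

Step 10 (Mitsunobu inversion). The electron-rich benzylic alkoxyphosphonium may ionise, which would erode inversion through ion-pair return, neighbouring-group participation or elimination. The fallback replaces substitution by oxidation and chelation-controlled reduction. Setting out from 16, the primary hydroxyl is silylated (t-BuPh2SiCl, imidazole, DMF) to methyl 4-({(1S,2S)-1-[4-(benzyloxy)-3-methoxyphenyl]-3-[(tert-butyldiphenylsilyl)oxy]-1-hydroxypropan-2-yl}oxy)-3-methoxybenzoate F2. The carbinol is oxidised with Dess–Martin periodinane to the ketone methyl 4-({(2S)-1-[4-(benzyloxy)-3-methoxyphenyl]-3-[(tert-butyldiphenylsilyl)oxy]-1-oxopropan-2-yl}oxy)-3-methoxybenzoate F3. Reduction with Zn(BH4)2 in Et2O at −30 °C, where zinc is chelated between the carbonyl and the guaiacyl ether oxygens, should deliver hydride to give the anti (erythro) alcohol methyl 4-({(1R,2S)-1-[4-(benzyloxy)-3-methoxyphenyl]-3-[(tert-butyldiphenylsilyl)oxy]-1-hydroxypropan-2-yl}oxy)-3-methoxybenzoate F4. Desilylation with Bu4NF in THF comes back to the route at 18.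

Step 15 (convergent alkylation). The dilithium carboxylate-enolate may convert poorly with the bulky bromide, through enolate decomposition on warming, aggregation or O-alkylation of the carboxylate. The fallback moves the quaternary centre to a butyrolactone enolate.
- Setting out from 9, the free acid is reduced through its mixed anhydride (i-BuOCOCl, N-methylmorpholine, THF, −15 °C; then NaBH4). Acid-catalysed lactonisation onto the dioxolanone carbonyl expels pivalaldehyde and gives (3S,4S)-4-[4-(allyloxy)-3-methoxybenzyl]-3-hydroxyoxolan-2-one F5.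
- Silylation (t-BuMe2SiCl, imidazole, DMF) gives (3S,4S)-4-[4-(allyloxy)-3-methoxybenzyl]-3-[(tert-butyldimethylsilyl)oxy]oxolan-2-one F6.
- Its lithium enolate (LiN(i-Pr)2, THF, −78 °C) is alkylated by 21 trans to the C4 benzyl group to give (3S,4S)-4-[4-(allyloxy)-3-methoxybenzyl]-3-[4-({(4R,5S)-4-[4-(benzyloxy)-3-methoxyphenyl]-2,2-dimethyl-1,3-dioxan-5-yl}oxy)-3-methoxybenzyl]-3-[(tert-butyldimethylsilyl)oxy]oxolan-2-one F7.
- LiAlH4 opens the lactone to (2S,3S)-3-[4-(allyloxy)-3-methoxybenzyl]-2-[4-({(4R,5S)-4-[4-(benzyloxy)-3-methoxyphenyl]-2,2-dimethyl-1,3-dioxan-5-yl}oxy)-3-methoxybenzyl]-2-[(tert-butyldimethylsilyl)oxy]butane-1,4-diol F8.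
- Bu4NF in THF removes the silyl group and comes back to the route at 24.

Further compounds
F1 | step 18 | (2S,3R)-2-[4-({(4R,5S)-4-[4-(benzyloxy)-3-methoxyphenyl]-2,2-dimethyl-1,3-dioxan-5-yl}oxy)-3-methoxybenzyl]-3-[(4-hydroxy-3-methoxyphenyl)(methoxy)methyl]butane-1,2,4-triol (epimers at the methoxy carbon) | COc1cc([C@H]2OC(C)(C)OC[C@@H]2Oc3ccc(C[C@@]([C@H](CO)C(OC)c4ccc(O)c(OC)c4)(O)CO)cc3OC)ccc1OCc5ccccc5
F2 | step 10 | methyl 4-({(1S,2S)-1-[4-(benzyloxy)-3-methoxyphenyl]-3-[(tert-butyldiphenylsilyl)oxy]-1-hydroxypropan-2-yl}oxy)-3-methoxybenzoate | COc1cc([C@H](O)[C@H](CO[Si](c4ccccc4)(c5ccccc5)C(C)(C)C)Oc2ccc(C(=O)OC)cc2OC)ccc1OCc3ccccc3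
F3 | step 10 | methyl 4-({(2S)-1-[4-(benzyloxy)-3-methoxyphenyl]-3-[(tert-butyldiphenylsilyl)oxy]-1-oxopropan-2-yl}oxy)-3-methoxybenzoate | COc1cc(C(=O)[C@H](CO[Si](c4ccccc4)(c5ccccc5)C(C)(C)C)Oc2ccc(C(=O)OC)cc2OC)ccc1OCc3ccccc3
F4 | step 10 | methyl 4-({(1R,2S)-1-[4-(benzyloxy)-3-methoxyphenyl]-3-[(tert-butyldiphenylsilyl)oxy]-1-hydroxypropan-2-yl}oxy)-3-methoxybenzoate | COc1cc([C@@H](O)[C@H](CO[Si](c4ccccc4)(c5ccccc5)C(C)(C)C)Oc2ccc(C(=O)OC)cc2OC)ccc1OCc3ccccc3
F5 | step 15 | (3S,4S)-4-[4-(allyloxy)-3-methoxybenzyl]-3-hydroxyoxolan-2-one | O=C1OC[C@H](Cc2ccc(OCC=C)c(OC)c2)[C@@H]1O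
F6 | step 15 | (3S,4S)-4-[4-(allyloxy)-3-methoxybenzyl]-3-[(tert-butyldimethylsilyl)oxy]oxolan-2-one | O=C1OC[C@H](Cc2ccc(OCC=C)c(OC)c2)[C@@H]1O[Si](C)(C)C(C)(C)C
F7 | step 15 | (3S,4S)-4-[4-(allyloxy)-3-methoxybenzyl]-3-[4-({(4R,5S)-4-[4-(benzyloxy)-3-methoxyphenyl]-2,2-dimethyl-1,3-dioxan-5-yl}oxy)-3-methoxybenzyl]-3-[(tert-butyldimethylsilyl)oxy]oxolan-2-one | COc1cc([C@H]2OC(C)(C)OC[C@@H]2Oc3ccc(C[C@@]4(O[Si](C)(C)C(C)(C)C)C(=O)OC[C@@H]4Cc5ccc(OCC=C)c(OC)c5)cc3OC)ccc1OCc6ccccc6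
F8 | step 15 | (2S,3S)-3-[4-(allyloxy)-3-methoxybenzyl]-2-[4-({(4R,5S)-4-[4-(benzyloxy)-3-methoxyphenyl]-2,2-dimethyl-1,3-dioxan-5-yl}oxy)-3-methoxybenzyl]-2-[(tert-butyldimethylsilyl)oxy]butane-1,4-diol | COc1cc([C@H]2OC(C)(C)OC[C@@H]2Oc3ccc(C[C@@]([C@H](CO)Cc4ccc(OCC=C)c(OC)c4)(O[Si](C)(C)C(C)(C)C)CO)cc3OC)ccc1OCc5ccccc5
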